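**Retrosynthetic overview**

1. Target ⇒ tricyclic bis-lactone in which the propanoate carboxyl is tied as an acylal to the oxygen on C3; neutral methanolysis unveils the methyl ester and the lactol OH (cis to C4) together. The bis-lactone comes from a dienyl lactone by copper hydride 1,4-reduction (sets C7a).
2. Dienyl lactone ⇒ acylal-tethered dienyne by rhodium-catalysed intramolecular alkyne–diene [4+2] coupling: C3a–C4 and C5–C6 form, the cyclohexene ring closes, and C3a is set by C3.
3. Dienyne ⇒ racemic 3-vinylbutenolide carbonate + (R)-2-methylalk-3-ynoic acid by a palladium-catalysed dynamic kinetic asymmetric acyloxylation (new; sets C3).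
4. Acid ⇒ (S)-1-ethynyl-1,3,3-trimethylcyclohexane + racemic tert-butyl 2-bromopropanoate by copper-catalysed enantioconvergent C(sp)–C(sp3) coupling (C4–C8 bond, sets C8). The alkyne comes from 3-methylcyclohexenone (asymmetric conjugate alkenylation sets C1′, then gem-dimethylation); the butenolide comes from 3-bromofuran (silyl-directed singlet-oxygen oxidation, Stille vinylation).
5. Ring order: trimethylcyclohexane ring (from the enone) and butenolide ring (from the furan) first; cyclohexene ring and a temporary δ-lactone ring together in the [4+2] step; δ-lactone ring opened last.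

Locants: isobenzofuranone numbering for the core (C1 lactone carbonyl, O2, C3 lactol carbon, C3a, C4–C7, C7a); C8 = propanoate α-carbon on C4, C9 = its carboxyl carbon; C1′ = quaternary ring carbon on C5.

Assumption: the lactol carbon C3 is treated as a defined centre (3R, OH cis to C4); it is made by retention from an acylal and kept under non-basic conditions, because lactols can epimerise by ring opening.

**Route**

Step 1
Reactants: 1 ethynyltrimethylsilane; 2 3-methylcyclohex-2-en-1-one
Product: 4 (3S)-3-methyl-3-[1-(trimethylsilyl)ethenyl]cyclohexan-1-one, via alkenylalane 3 (not isolated)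
Conditions: 1, i-Bu2AlH (1.0 equiv), hexanes/THF, 55 °C; then 2, CuCl2·2H2O (5 mol %), chiral sulfonate-bearing N-heterocyclic carbene ligand (5 mol %, enantiomer giving S), THF, −78 → 4 °C; aq. KNaC4H4O6
Reagents that add atoms: none
Why: NHC–copper-catalysed enantioselective conjugate addition of a silicon-substituted alkenylaluminium (from regioselective hydroalumination of 1) to a β-methyl cyclic enone; the chiral copper–carbene complex discriminates the enone faces and sets the quaternary centre C1′ as S.

Step 2
Reactants: 4 (3S)-3-methyl-3-[1-(trimethylsilyl)ethenyl]cyclohexan-1-one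
Product: 5 trimethyl{1-[(1S)-1,3,3-trimethylcyclohexyl]ethenyl}silane
Conditions: Me2Zn (2.5 equiv), TiCl4 (2.5 equiv), CH2Cl2, −40 °C; then 4, −40 → 25 °C
Reagents that add atoms: dimethylzinc, C[Zn]C
Why: Reetz geminal dimethylation: Me2TiCl2 made from Me2Zn and TiCl4 adds one methyl to the ketone, the tertiary titanium alkoxide ionises and takes up the second methyl, so C=O becomes CMe2 without touching C1′ or the vinylsilane.

Step 3
Reactants: 5 trimethyl{1-[(1S)-1,3,3-trimethylcyclohexyl]ethenyl}silane
Product: 6 (1S)-1-(1-iodoethenyl)-1,3,3-trimethylcyclohexane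
Conditions: NIS (1.3 equiv), MeCN/ClCH2CN 4:1, 0 → 25 °C, dark
Reagents that add atoms: N-iodosuccinimide, O=C1CCC(=O)N1I
Why: Electrophilic ipso-iododesilylation of the vinylsilane, which exchanges SiMe3 for iodine on the same carbon.

Step 4
Reactants: 6 (1S)-1-(1-iodoethenyl)-1,3,3-trimethylcyclohexane
Product: 7 (1S)-1-ethynyl-1,3,3-trimethylcyclohexane
Conditions: Bu4NF·3H2O (5 equiv), DMF, 60 °C
Reagents that add atoms: none
Why: Fluoride-mediated anti-dehydroiodination (E2) of the 2-iodo-1-alkene gives the terminal alkyne; the neighbouring quaternary carbon has no hydrogen, so no allene can form.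

Step 5
Reactants: 8 2-bromopropanoyl bromide
Product: 9 tert-butyl 2-bromopropanoate (racemic)
Conditions: t-BuOH (1.2 equiv), pyridine (1.2 equiv), Et2O, 0 → 25 °C
Reagents that add atoms: tert-butanol, CC(C)(C)O
Why: Acylation of tert-butanol by the acid bromide (nucleophilic acyl substitution); the racemate is what the next step needs.

Step 6
Reactants: 7 (1S)-1-ethynyl-1,3,3-trimethylcyclohexane; 9 tert-butyl 2-bromopropanoate
Product: 10 tert-butyl (2R)-2-methyl-4-[(1S)-1,3,3-trimethylcyclohexyl]but-3-ynoate
Conditions: CuI (10 mol %), cinchona-derived chiral N,N,P ligand (12 mol %, enantiomer giving R), Cs2CO3 (2 equiv), Et2O, 20 °C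
Reagents that add atoms: none
Why: Copper-catalysed enantioconvergent radical C(sp3)–C(sp) cross-coupling (asymmetric Sonogashira type, best documented for α-bromo amides): the chiral copper catalyst turns racemic 9 into a planar α-ester radical and joins it to the alkynyl group of 7 on one face, forming the C4–C8 bond and setting C8 as R.

Step 7
Reactants: 10 tert-butyl (2R)-2-methyl-4-[(1S)-1,3,3-trimethylcyclohexyl]but-3-ynoate
Product: 11 (2R)-2-methyl-4-[(1S)-1,3,3-trimethylcyclohexyl]but-3-ynoic acid
Conditions: CF3CO2H/CH2Cl2 1:4, 0 → 20 °C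
Reagents that add atoms: none
Why: Acidolysis of the tert-butyl ester (loss of isobutene) frees the acid without base, so the propargylic centre C8 is not epimerised and the alkyne does not isomerise to an allene.

Step 8
Reactants: 12 3-bromofuran
Product: 14 3-bromo-2-(trimethylsilyl)furan, via lithiofuran 13 (not isolated)
Conditions: LiN(i-Pr)2 (1.05 equiv), THF, −78 °C; then Me3SiCl, −78 → 0 °C
Reagents that add atoms: chlorotrimethylsilane, C[Si](C)(C)Cl
Why: Regioselective deprotonation of 3-bromofuran at C2 (flanked by O and Br) at −78 °C and silylation of the lithiofuran.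

Step 9
Reactants: 14 3-bromo-2-(trimethylsilyl)furan
Product: 15 3-bromo-5-hydroxyfuran-2(5H)-one (racemic)
Conditions: O2, visible light, tetraphenylporphyrin (0.5 mol %), CH2Cl2, −78 °C; then H2O, 0 °C
Reagents that add atoms: oxygen, O=O
Why: Singlet-oxygen photooxygenation of the 2-silylfuran (silyl-directed furan oxidation) places the lactone carbonyl regiospecifically on the former C–Si carbon and gives the γ-hydroxybutenolide after hydrolysis.

Step 10
Reactants: 15 3-bromo-5-hydroxyfuran-2(5H)-one; 16 trimethyl(vinyl)stannane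
Product: 17 5-hydroxy-3-vinylfuran-2(5H)-one (racemic)
Conditions: Pd2(dba)3 (2.5 mol %), AsPh3 (10 mol %), THF, 45 °C
Reagents that add atoms: none
Why: Stille cross-coupling (oxidative addition of zerovalent palladium into the vinylic C–Br bond, vinyl transfer from tin, reductive elimination) under neutral conditions that the free lactol tolerates; it forms the future C7–C7a bond.

Step 11
Reactants: 17 5-hydroxy-3-vinylfuran-2(5H)-one
Product: 18 tert-butyl (5-oxo-4-vinyl-2,5-dihydrofuran-2-yl) carbonate (racemic)
Conditions: Boc2O (1.2 equiv), DMAP (5 mol %), CH2Cl2, 0 °C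
Reagents that add atoms: di-tert-butyl dicarbonate, CC(C)(C)OC(=O)OC(=O)OC(C)(C)C
Why: DMAP-catalysed O-acylation of the lactol hydroxyl gives the allylic acetal carbonate, an ionisable leaving group for the next step.

Step 12
Reactants: 11 (2R)-2-methyl-4-[(1S)-1,3,3-trimethylcyclohexyl]but-3-ynoic acid; 18 tert-butyl (5-oxo-4-vinyl-2,5-dihydrofuran-2-yl) carbonate
Product: 19 (2R)-5-oxo-4-vinyl-2,5-dihydrofuran-2-yl (2R)-2-methyl-4-[(1S)-1,3,3-trimethylcyclohexyl]but-3-ynoate
Conditions: Pd2(dba)3·CHCl3 (2.5 mol %), DACH-phenyl Trost ligand (7.5 mol %, enantiomer giving the R acetal), Bu4NCl (30 mol %), CH2Cl2, 0 °C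
Reagents that add atoms: none
Why: Proposed new method: zerovalent palladium ionises both enantiomers of 18 with loss of CO2 and tert-butoxide to π-allyl (2-oxyfuran) complexes that interconvert faster than they are attacked, the carboxylate of 11 (formed by the tert-butoxide, no added base) then attacks the acetal carbon of the complex that fits the chiral diphosphine pocket, so the catalyst sets C3 as R and C8 is untouched; the closest known reaction types are the palladium-catalysed dynamic kinetic asymmetric substitution of 5-acyloxy-2(5H)-furanones by phenols and the palladium-catalysed deracemisation of cyclic allylic carbonates with carboxylate nucleophiles.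

Step 13
Reactants: 19 (2R)-5-oxo-4-vinyl-2,5-dihydrofuran-2-yl (2R)-2-methyl-4-[(1S)-1,3,3-trimethylcyclohexyl]but-3-ynoate
Product: 20 tricyclic dienyl bis-lactone (3R,3aS,8R,1′S): cyclohexa-1,4-diene (C4=C5 and C7=C7a) fused to the γ-lactone C1(=O)–O2–C3–C3a–C7a and to the δ-lactone C3–O–C9(=O)–C8(Me)–C4–C3a; C5 carries the trimethylcyclohexyl group; H3 and H3a cis
Conditions: [Rh(cod)(C10H8)]SbF6 (5 mol %), CH2Cl2 (0.02 M), 25 °C
Reagents that add atoms: none
Why: Rhodium-catalysed intramolecular [4+2] coupling of a tethered alkyne and diene (oxidative cyclometallation at cationic monovalent rhodium, then reductive elimination) forms C3a–C4 and C5–C6 and the cyclohexene ring; the four-atom acylal tether delivers C4 to the C3a face that carries the acyloxy group, so C3a is set by C3, and the R methyl on C8 points away from the bulky C1′ group (matched case).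

Step 14
Reactants: 20 tricyclic dienyl bis-lactone
Product: 21 tricyclic bis-lactone (3S,3aR,7aR,8R,1′S): as 20 but with C7–C7a saturated and the γ-lactone cis-fused (H3, H3a and H7a on the same face)
Conditions: [(Ph3P)CuH]6 (0.4 equiv), toluene, 0 → 25 °C; then sat. aq. NH4Cl
Reagents that add atoms: none
Why: Copper hydride conjugate reduction touches only the α,β-unsaturated γ-lactone (the tetrasubstituted C4=C5 and the saturated acylal lactone are inert), and protonation at C7a from the convex face (the face of H3a) gives the cis ring fusion.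

Step 15
Reactants: 21 tricyclic bis-lactone
Product: 22 methyl (2R)-2-{(3R,3aR,7aR)-3-hydroxy-1-oxo-5-[(1S)-1,3,3-trimethylcyclohexyl]-1,3,3a,6,7,7a-hexahydro-2-benzofuran-4-yl}propanoate (CNP0280354.1)
Conditions: MeOH/toluene 1:3, Zn4(OCOCF3)6O (3 mol %), 40 °C
Reagents that add atoms: methanol, CO
Why: Neutral zinc-cluster-catalysed transesterification (methanolysis) at the more strained δ-acylal carbonyl C9; the C3–O bond is not broken, so the hemiacetal oxygen is released as the lactol OH with retention (cis to C4), and the γ-lactone, C8 and the other centres are untouched under non-basic conditions.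

**Compound list**

1 | ethynyltrimethylsilane | C#C[Si](C)(C)C | starting material
2 | 3-methylcyclohex-2-en-1-one | CC1=CC(=O)CCC1 | starting material
3 | diisobutyl[1-(trimethylsilyl)ethenyl]aluminium | C=C([Si](C)(C)C)[Al](CC(C)C)CC(C)C | intermediate
4 | (3S)-3-methyl-3-[1-(trimethylsilyl)ethenyl]cyclohexan-1-one | C=C([Si](C)(C)C)[C@@]1(C)CCCC(=O)C1 | intermediate
5 | trimethyl{1-[(1S)-1,3,3-trimethylcyclohexyl]ethenyl}silane | C=C([Si](C)(C)C)[C@@]1(C)CCCC(C)(C)C1 | intermediate
6 | (1S)-1-(1-iodoethenyl)-1,3,3-trimethylcyclohexane | C=C(I)[C@@]1(C)CCCC(C)(C)C1 | intermediate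
7 | (1S)-1-ethynyl-1,3,3-trimethylcyclohexane | C#C[C@@]1(C)CCCC(C)(C)C1 | intermediate
8 | 2-bromopropanoyl bromide | CC(Br)C(=O)Br | starting material
9 | tert-butyl 2-bromopropanoate (racemic) | CC(Br)C(=O)OC(C)(C)C | intermediate
10 | tert-butyl (2R)-2-methyl-4-[(1S)-1,3,3-trimethylcyclohexyl]but-3-ynoate | CC(C)(C)OC(=O)[C@H](C)C#C[C@@]1(C)CCCC(C)(C)C1 | intermediate
11 | (2R)-2-methyl-4-[(1S)-1,3,3-trimethylcyclohexyl]but-3-ynoic acid | OC(=O)[C@H](C)C#C[C@@]1(C)CCCC(C)(C)C1 | intermediate
12 | 3-bromofuran | Brc1ccoc1 | starting material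
13 | (3-bromofuran-2-yl)lithium | [Li]c1occc1Br | intermediate
14 | 3-bromo-2-(trimethylsilyl)furan | C[Si](C)(C)c1occc1Br | intermediate
15 | 3-bromo-5-hydroxyfuran-2(5H)-one (racemic) | OC1OC(=O)C(Br)=C1 | intermediate
16 | trimethyl(vinyl)stannane | C=C[Sn](C)(C)C | starting material
17 | 5-hydroxy-3-vinylfuran-2(5H)-one (racemic) | OC1OC(=O)C(C=C)=C1 | intermediate
18 | tert-butyl (5-oxo-4-vinyl-2,5-dihydrofuran-2-yl) carbonate (racemic) | CC(C)(C)OC(=O)OC1OC(=O)C(C=C)=C1 | intermediate
19 | (2R)-5-oxo-4-vinyl-2,5-dihydrofuran-2-yl (2R)-2-methyl-4-[(1S)-1,3,3-trimethylcyclohexyl]but-3-ynoate | O=C1O[C@@H](OC(=O)[C@H](C)C#C[C@@]2(C)CCCC(C)(C)C2)C=C1C=C | intermediate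
20 | tricyclic dienyl bis-lactone (3R,3aS,8R,1′S); C4=C5 and C7=C7a; δ-lactone C3–O–C9(=O)–C8–C4–C3a; H3 and H3a cis | O=C3[C@H](C)C1=C([C@@]2(C)CCCC(C)(C)C2)CC=C2C(=O)O[C@@H](O3)[C@@H]12 | intermediate
21 | tricyclic bis-lactone (3S,3aR,7aR,8R,1′S); as 20 with C7–C7a saturated and cis ring fusion | O=C3[C@H](C)C1=C([C@@]2(C)CCCC(C)(C)C2)CC[C@H]2C(=O)O[C@@H](O3)[C@@H]12 | intermediate
22 | methyl (2R)-2-{(3R,3aR,7aR)-3-hydroxy-1-oxo-5-[(1S)-1,3,3-trimethylcyclohexyl]-1,3,3a,6,7,7a-hexahydro-2-benzofuran-4-yl}propanoate | COC(=O)[C@H](C)C1=C([C@@]2(C)CCCC(C)(C)C2)CC[C@H]2C(=O)O[C@@H](O)[C@@H]12 | target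

**Step count**

Total step count: 15. Longest linear sequence: 10 steps (1, 2, 3, 4, 6, 7, 12, 13, 14, 15); the bromoester branch (step 5) and the butenolide branch (steps 8–11) run in parallel.

**Three steps most likely to fail**

Step 6 (enantioconvergent alkynylation). α-Bromo esters are less proven than α-bromo amides in this coupling, the acetylene is very bulky, and the product has an acidic propargylic hydrogen. The fallback replaces catalytic control by an auxiliary-controlled alkylation; it sets out from alkyne 7 and comes back to the route at acid 11, bypassing 8–10. Alkyne 7 is deprotonated and alkylated with oxirane (n-BuLi, BF3·OEt2, THF, −78 °C) to give 4-[(1S)-1,3,3-trimethylcyclohexyl]but-3-yn-1-ol F1. CrO3/H2SO4 in acetone oxidises it to 4-[(1S)-1,3,3-trimethylcyclohexyl]but-3-ynoic acid F2. (COCl)2 with catalytic DMF gives 4-[(1S)-1,3,3-trimethylcyclohexyl]but-3-ynoyl chloride F3, which acylates lithiated (4R)-4-benzyl-1,3-oxazolidin-2-one to give the imide (4R)-4-benzyl-3-{4-[(1S)-1,3,3-trimethylcyclohexyl]but-3-ynoyl}-1,3-oxazolidin-2-one F4. NaN(SiMe3)2 then MeI in THF at −78 °C (Evans alkylation) methylates it on the face away from the benzyl group to give (4R)-4-benzyl-3-{(2R)-2-methyl-4-[(1S)-1,3,3-trimethylcyclohexyl]but-3-ynoyl}-1,3-oxazolidin-2-one F5. LiOH/H2O2 in THF/H2O at 0 °C removes the auxiliary and gives 11.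

Step 12 (the proposed new acyloxylation). The product is itself an ionisable allylic acylal, so the catalyst may erode the ratio at C3, and the dienyl π system offers other sites of attack. The fallback gives up catalyst control for a separation, using known chemistry; it sets out from acid 11 and lactol 17 (carbonate 18 is not made) and comes back at 19. A Mitsunobu esterification at the lactol hydroxyl (PPh3, DIAD, THF, 0 °C) does not activate the acid, so C8 is safe. It gives a roughly 1:1 mixture of 19 and its epimer at the acetal carbon, (2S)-5-oxo-4-vinyl-2,5-dihydrofuran-2-yl (2R)-2-methyl-4-[(1S)-1,3,3-trimethylcyclohexyl]but-3-ynoate F6. The two are separated by chromatography and only 19 is carried on. In step 13 the R methyl on C8 fits only the 19 series, which also discriminates against traces of the epimer.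

Step 13 (rhodium-catalysed [4+2]). Cationic rhodium may ionise the acylal or isomerise the 1,4-diene, and the diene is electron-poor while the alkyne is bulky. The fallback drops metal catalysis for a purely pericyclic ring closure; it sets out from 19 and comes back at 20. Compound 19 is heated at high dilution (0.005 M in 1,2-dichlorobenzene, BHT, 160 °C, sealed tube) in a thermal inverse-electron-demand intramolecular Diels–Alder reaction of the ester-tethered dienyne. The same tether gives the same C3a configuration, and no compound outside the list is made.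

**Further compounds**

F1 | step 6 | 4-[(1S)-1,3,3-trimethylcyclohexyl]but-3-yn-1-ol | OCCC#C[C@@]1(C)CCCC(C)(C)C1
F2 | step 6 | 4-[(1S)-1,3,3-trimethylcyclohexyl]but-3-ynoic acid | OC(=O)CC#C[C@@]1(C)CCCC(C)(C)C1
F3 | step 6 | 4-[(1S)-1,3,3-trimethylcyclohexyl]but-3-ynoyl chloride | ClC(=O)CC#C[C@@]1(C)CCCC(C)(C)C1
F4 | step 6 | (4R)-4-benzyl-3-{4-[(1S)-1,3,3-trimethylcyclohexyl]but-3-ynoyl}-1,3-oxazolidin-2-one | O=C1OC[C@@H](Cc2ccccc2)N1C(=O)CC#C[C@@]3(C)CCCC(C)(C)C3
F5 | step 6 | (4R)-4-benzyl-3-{(2R)-2-methyl-4-[(1S)-1,3,3-trimethylcyclohexyl]but-3-ynoyl}-1,3-oxazolidin-2-one | O=C1OC[C@@H](Cc2ccccc2)N1C(=O)[C@H](C)C#C[C@@]3(C)CCCC(C)(C)C3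
F6 | step 12 | (2S)-5-oxo-4-vinyl-2,5-dihydrofuran-2-yl (2R)-2-methyl-4-[(1S)-1,3,3-trimethylcyclohexyl]but-3-ynoate | O=C1O[C@H](OC(=O)[C@H](C)C#C[C@@]2(C)CCCC(C)(C)C2)C=C1C=C
F0 | step 13 | none | none
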